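(The earlier runs and the new flask were generated by integration for substances that don't exist; scatter was added.)

I began from a one-step world, where starting material and partner become product and the catalyst comes back unchanged. These were the flasks, and what I had to say about them.

the same everywhere: catalyst 6.00 mM
- ochre: starting material 200 mM; partner 220 mM
- violet: starting material 300 mM; partner 220 mM
- teal: starting material 200 mM; partner 440 mM
- green: starting material 200 mM; partner 220 mM; product 100 mM; time 71 min

- ochre run (time / min: [product] / mM): 10: 20.8; 20: 39.3; 30: 56.2; 41: 68.6; 51: 75.9; 61: 81.9; 71: 85.5
- violet run (time / min: [product] / mM): 10: 31.8; 20: 58.4; 30: 81.5; 41: 96.9; 51: 105.9; 61: 109.1; 71: 111.6
- teal run (time / min: [product] / mM): 10: 23.1; 20: 41.3; 30: 57.9; 41: 74.9; 51: 87.2; 61: 95.5; 71: 102.4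

(scatter of a reading: 1 mM)

- Overall: starting material + partner -> product, with catalyst as catalyst.
- Constant volume, constant temperature.
- Readings of a species count what is bound in complexes too.
- "The second partner" is partner.
- An order is taken over about fifteen percent of the charge, up and down.
- A share of product counts the product that was charged too.

- reaction order in [partner] at the outset, round the charge of the ochre run, defined at two percent of the starting material turned into product
- reaction order in [starting material] at the outset, round the charge of the ochre run, defined at two percent of the starting material turned into product (one fixed amount of product, the same in the runs compared)
- product in the green run at 71 min, as a share of the starting material charged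
- which of these the readings show (the product binds the second partner / the catalyst rests as a dimer / the second partner is lost by itself / the substrate ties up the catalyst / the product kills the catalyst / nothing beyond the main steps)

The green run is the ochre charge with product added at the start, so I wanted one number to carry from ochre to green. I counted turnovers. The ochre run made 85.5 mM by 71 min on 6.00 mM of catalyst, a count of 14.2. This turnover count, the product made per catalyst charged by that time, is the usual turnover number. It says how many rounds the catalyst had made on average.

If the charged product stayed idle, green would repeat that count. For the green run I reckoned 85.5 mM made, so 92.8 % of the starting material charged, the charged product included.

Was one number enough? By 71 min the violet run stood at 18.6 and the teal run at 17.1, both higher than ochre. So the count moves with the charge, but green has the ochre amounts of starting material, partner and catalyst. The idle product was the real assumption. The teal run held more product than the ochre run at 71 min. Yet between 61 min and 71 min it gained 6.90 mM, more than the 3.60 mM of ochre. But the teal run was also charged with 440 mM of partner against 220 mM in ochre, so two things differed, and I took this only as a sign against harmful product.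

The forecast gave 0.15 for the order in partner, 1 for the order in starting material and 93 % for green, and it judged that the second partner is lost by itself. Its words were “Product is therefore innocent, so green should follow ochre”.

The simulation gave 93.1 % for green, 0.062 for the order in partner and 1.0 for the order in starting material, and it showed that the second partner is lost by itself.

    catalyst + partner ⇌ catalyst-reagent complex, settled at all times (80.30 M⁻¹)
    catalyst-reagent complex + starting material → product + catalyst (1.998 M⁻¹ min⁻¹)
    partner → lost reagent (0.03060 min⁻¹)

A fit in which the product kills the catalyst gave 77.9 % for green. In turnovers, that fit asks for 9.30. The ochre reading gave 14.2, and the green run made 14.4 turnovers.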